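**Retrosynthetic overview**

1. Feature: ring A is a phloroglucinol whose three oxygens all differ (O1 on C8a is the ring ether, C5 carries OMe, C7 a free OH), with the lavandulyl chain on C8 next to C8a. Ring A is therefore built from an acyclic diene that already carries every substituent.
2. Key disconnection: C4a–C5 and C8–C8a. Ring A is grown on the C5=C6 bond of the (2S)-5-bromo-2-aryl-2,3-dihydropyran-4-one 6 with the 1,1-dimethoxy-3-silyloxy diene 25 in a polar [4+2] closure, then aromatised by loss of methanol and HBr to give 27.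
3. Dienophile 6: asymmetric hetero-Diels–Alder reaction of aldehyde 1 with silyloxy diene 2 (sets C2, closes ring C), then C5 bromination.
4. Diene 25: auxiliary-controlled deconjugative prenylation (sets C2''), reduction to (S)-lavandulol 14, malonate homologation to acid 21, acylation of 1,1-dimethoxyethene, enol silylation.
5. Ring order: ring B comes with 1, ring C is made in step 1, ring A in step 11; desilylation gives kushenol U 28.

Key step: step 11

Assumption: the (S)-BINOL–Ti(OiPr)4 catalyst is taken to deliver the diene to the Si face of aldehyde 1 (the sense known for allyl transfer with this catalyst), which gives (2S)-4; if the sense proves opposite, (R)-BINOL is used and nothing else changes.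

Remark: (S)-lavandulol has the spatial arrangement of the (2''R) side chain; the descriptor changes only because CH2OH outranks isopropenyl whereas CH2Ar does not.

**Route**

Step 1
Reactants: 1 4-(tert-butyldimethylsilyloxy)benzaldehyde; 2 (E)-1-methoxy-3-(trimethylsilyloxy)buta-1,3-diene
Product: 4 (2S)-2-[4-(tert-butyldimethylsilyloxy)phenyl]-2,3-dihydro-4H-pyran-4-one, via silyl aldol adduct 3 (not isolated)
Conditions: (S)-BINOL (20 mol%), Ti(OiPr)4 (10 mol%), 4 Å MS, Et2O, −20 °C; then CF3CO2H, CH2Cl2, 0 °C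
Reagents that add atoms: none
Why: BINOL–titanium-catalysed hetero-Diels–Alder reaction by the Mukaiyama aldol/cyclisation pathway, in which the chiral titanium complex shields one face of the bound aldehyde so that the diene terminus adds to the Si face and sets C2 as S, and acid then closes adduct 3 to the pyranone with loss of methanol.

Step 2
Reactants: 4 (2S)-2-[4-(tert-butyldimethylsilyloxy)phenyl]-2,3-dihydro-4H-pyran-4-one
Product: 6 (2S)-5-bromo-2-[4-(tert-butyldimethylsilyloxy)phenyl]-2,3-dihydro-4H-pyran-4-one, via dibromide 5 (not isolated)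
Conditions: Br2 (1.0 equiv), CH2Cl2, −78 °C; then Et3N, −78 → 0 °C
Reagents that add atoms: bromine, BrBr
Why: Addition–elimination α-bromination of an enone, in which bromine adds across the electron-rich enol ether bond C5=C6 faster than it attacks the silyloxyarene and Et3N removes the acidic C5–H with loss of the anomeric bromide, C2 not being involved.

Step 3
Reactants: 7 (4S)-4-benzyl-1,3-oxazolidin-2-one; 8 3-methylbut-2-enoyl chloride
Product: 10 (4S)-4-benzyl-3-(3-methylbut-2-enoyl)-1,3-oxazolidin-2-one, via lithium oxazolidinide 9 (not isolated)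
Conditions: n-BuLi, THF, −78 °C; then 8, −78 → 0 °C
Reagents that add atoms: none
Why: Standard N-acylation of the lithiated oxazolidinone auxiliary by an acid chloride, which leaves the stereocentre of 7 untouched.

Step 4
Reactants: 10 (4S)-4-benzyl-3-(3-methylbut-2-enoyl)-1,3-oxazolidin-2-one; 11 1-bromo-3-methylbut-2-ene
Product: 13 (4S)-4-benzyl-3-[(2S)-5-methyl-2-(prop-1-en-2-yl)hex-4-enoyl]-1,3-oxazolidin-2-one, via sodium dienolate 12 (not isolated)
Conditions: NaN(SiMe3)2, THF, −78 °C; then 11, −78 → −30 °C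
Reagents that add atoms: none
Why: Evans deconjugative alkylation, in which γ-deprotonation gives the chelated (Z)-dienolate that is alkylated at the α-carbon on the face opposite the benzyl group, which sets the future C2'' (2S in the imide, isopropenyl taking the place of the usual α-alkyl group).

Step 5
Reactants: 13 (4S)-4-benzyl-3-[(2S)-5-methyl-2-(prop-1-en-2-yl)hex-4-enoyl]-1,3-oxazolidin-2-one
Product: 14 (S)-lavandulol, (2S)-5-methyl-2-(prop-1-en-2-yl)hex-4-en-1-ol
Conditions: LiBH4, MeOH (1 equiv), Et2O, 0 °C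
Reagents that add atoms: none
Why: Reductive cleavage of the imide by LiBH4 releases the primary alcohol and the auxiliary without epimerising the α-stereocentre or moving the β,γ-double bond.

Step 6
Reactants: 14 (S)-lavandulol
Product: 15 (S)-lavandulyl iodide, (3S)-3-(iodomethyl)-2,6-dimethylhepta-1,5-diene
Conditions: I2, PPh3, imidazole, CH2Cl2, 0 °C → rt
Reagents that add atoms: iodine, II
Why: Appel-type iodination replaces the hydroxyl group by SN2 at the CH2 carbon, so the neighbouring stereocentre and both alkenes are not involved.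

Step 7
Reactants: 15 (S)-lavandulyl iodide; 16 dimethyl malonate
Product: 18 dimethyl 2-[(2R)-5-methyl-2-(prop-1-en-2-yl)hex-4-en-1-yl]propanedioate, via sodium dimethyl malonate 17 (not isolated)
Conditions: NaH, 16 (3 equiv), THF/DMF, 0 °C; then 15, 70 °C
Reagents that add atoms: none
Why: Malonic ester alkylation, in which the soft malonate anion displaces the β-branched primary iodide by SN2 in a dipolar aprotic medium and the excess of malonate suppresses dialkylation.

Step 8
Reactants: 18 dimethyl 2-[(2R)-5-methyl-2-(prop-1-en-2-yl)hex-4-en-1-yl]propanedioate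
Product: 21 (4S)-7-methyl-4-(prop-1-en-2-yl)oct-6-enoic acid, via dipotassium malonate 19 (not isolated), via malonic acid 20 (not isolated)
Conditions: KOH, MeOH/H2O, reflux; then aq. HCl, 0 °C, extraction; then pyridine, reflux
Reagents that add atoms: potassium hydroxide, [K+].[OH-]
Why: Saponification and thermal decarboxylation complete the malonic ester synthesis and give the two-carbon homologue, whose stereocentre is γ to the carboxyl group and cannot epimerise.

Step 9
Reactants: 21 (4S)-7-methyl-4-(prop-1-en-2-yl)oct-6-enoic acid; 22 1,1-dimethoxyethene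
Product: 24 (6S)-1,1-dimethoxy-9-methyl-6-(prop-1-en-2-yl)deca-1,8-dien-3-one, via acid chloride 23 (not isolated)
Conditions: 1-chloro-N,N,2-trimethylprop-1-en-1-amine, CH2Cl2, 0 °C → rt; then 22 (2.5 equiv), 0 °C → rt
Reagents that add atoms: none
Why: The chloroenamine forms the acid chloride without free HCl (which would add to the alkenes), and C-acylation of the ketene acetal followed by proton loss to a second equivalent of 22 gives the β,β-dimethoxy enone.

Step 10
Reactants: 24 (6S)-1,1-dimethoxy-9-methyl-6-(prop-1-en-2-yl)deca-1,8-dien-3-one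
Product: 25 (3Z,6R)-3-(tert-butyldimethylsilyloxy)-1,1-dimethoxy-9-methyl-6-(prop-1-en-2-yl)deca-1,3,8-triene
Conditions: TBSOTf, Et3N, Et2O, −78 → 0 °C; pentane filtration, used crude
Reagents that add atoms: tert-butyldimethylsilyl trifluoromethanesulfonate, CC(C)(C)[Si](C)(C)OS(=O)(=O)C(F)(F)F
Why: Soft enolisation, in which O-silylation of the vinylogous carbonate carbonyl and deprotonation by Et3N at C4, the only enolisable position, give the cross-conjugated silyl dienol ether, the (Z)-isomer with the chain pointing away from the diene being the one usually favoured under amine/silyl triflate conditions.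

Step 11
Reactants: 6 (2S)-5-bromo-2-[4-(tert-butyldimethylsilyloxy)phenyl]-2,3-dihydro-4H-pyran-4-one; 25 (3Z,6R)-3-(tert-butyldimethylsilyloxy)-1,1-dimethoxy-9-methyl-6-(prop-1-en-2-yl)deca-1,3,8-triene
Product: 27 (2S)-7-(tert-butyldimethylsilyloxy)-2-[4-(tert-butyldimethylsilyloxy)phenyl]-5-methoxy-8-[(2R)-5-methyl-2-(prop-1-en-2-yl)hex-4-en-1-yl]-2,3-dihydro-4H-chromen-4-one, via bromo ketal cycloadduct 26 (not isolated)
Conditions: 25 (1.5 equiv), TBSOTf (1.2 equiv, slow addition), 2,6-di-tert-butyl-4-methylpyridine (2.5 equiv), CH2Cl2, −78 → 0 °C; NaHCO3 quench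
Reagents that add atoms: none
Why: Proposed new method: the silyl triflate O-silylates the C4 carbonyl of 6 to a 4-silyloxy-dihydropyrylium ion whose electrophilic ring carbon C6 (future C8a) is attacked by the most nucleophilic diene terminus C4 (future C8) in a vinylogous Mukaiyama–Michael addition, and the resulting bromo enol silane then attacks the dimethoxy-stabilised cationic carbon C1 of the diene (future C5), so that ring A closes as a six-membered carbocycle in a polar, stepwise [4+2] sense (second bond 6-enolexo with respect to the nucleophile) and the silyl triflate is released. The closest known reactions are the Diels–Alder/aromatisation of 1,1-dialkoxy-3-silyloxy dienes with haloquinones and the silyl-triflate-mediated additions of 1,3-bis(silyloxy) dienes to chromones and of silyl enol ethers to 2-aryl-2,3-dihydropyran-4-ones; what is new is an α-bromo vinylogous ester as the two-carbon partner. Cycloadduct 26 then loses methanol from the C5 ketal (taken up as the methyl silyl ether) and HBr across C4a–C8a, the second loss driven by aromatisation, which leaves OMe on C5, the silyl ether on C7, the side chain on C8 and the ring oxygen on C8a. No stereocentre of 27 is formed here: C4a, C8 and C8a of 26 are erased on aromatisation, so diene geometry and endo/exo or facial mixtures converge, while C2 and C2'' are spectators. The step needs regioselectivity (C8 to C8a) and 1,4- over 1,2-addition, both secured by the polarity match between the vinylogous ketene acetal terminus and the oxocarbenium carbon, and it needs C2 to keep its configuration, which the low temperature, the slow addition of the silyl triflate and a hindered base that does not enolise C3 are meant to secure.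

Step 12
Reactants: 27 (2S)-7-(tert-butyldimethylsilyloxy)-2-[4-(tert-butyldimethylsilyloxy)phenyl]-5-methoxy-8-[(2R)-5-methyl-2-(prop-1-en-2-yl)hex-4-en-1-yl]-2,3-dihydro-4H-chromen-4-one
Product: 28 kushenol U, (2S)-7-hydroxy-2-(4-hydroxyphenyl)-5-methoxy-8-[(2R)-5-methyl-2-(prop-1-en-2-yl)hex-4-en-1-yl]-2,3-dihydro-4H-chromen-4-one
Conditions: HF·pyridine, excess pyridine, THF, 0 °C → rt
Reagents that add atoms: none
Why: Fluoride cleavage of both aryl silyl ethers under buffered, non-basic conditions, which avoids phenoxide-induced opening of the flavanone at C2 and should leave the two alkenes untouched.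

**Compound list**

1 | 4-(tert-butyldimethylsilyloxy)benzaldehyde | CC(C)(C)[Si](C)(C)Oc1ccc(C=O)cc1 | starting material
2 | (E)-1-methoxy-3-(trimethylsilyloxy)buta-1,3-diene | CO/C=C/C(=C)O[Si](C)(C)C | starting material
3 | (1E,5S)-5-[4-(tert-butyldimethylsilyloxy)phenyl]-1-methoxy-5-(trimethylsilyloxy)pent-1-en-3-one (silyl aldol adduct) | CO/C=C/C(=O)C[C@H](O[Si](C)(C)C)c1ccc(O[Si](C)(C)C(C)(C)C)cc1 | intermediate
4 | (2S)-2-[4-(tert-butyldimethylsilyloxy)phenyl]-2,3-dihydro-4H-pyran-4-one | O=C1C=CO[C@H](c2ccc(O[Si](C)(C)C(C)(C)C)cc2)C1 | intermediate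
5 | (2S)-5,6-dibromo-2-[4-(tert-butyldimethylsilyloxy)phenyl]tetrahydro-4H-pyran-4-one (mixture at C5 and C6) | BrC1O[C@H](c2ccc(O[Si](C)(C)C(C)(C)C)cc2)CC(=O)C1Br | intermediate
6 | (2S)-5-bromo-2-[4-(tert-butyldimethylsilyloxy)phenyl]-2,3-dihydro-4H-pyran-4-one | O1[C@H](c2ccc(O[Si](C)(C)C(C)(C)C)cc2)CC(=O)C(Br)=C1 | intermediate
7 | (4S)-4-benzyl-1,3-oxazolidin-2-one | O=C1N[C@@H](Cc2ccccc2)CO1 | starting material
8 | 3-methylbut-2-enoyl chloride | CC(C)=CC(Cl)=O | starting material
9 | lithium (4S)-4-benzyl-2-oxo-1,3-oxazolidin-3-ide | [Li+].O=C1[N-][C@@H](Cc2ccccc2)CO1 | intermediate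
10 | (4S)-4-benzyl-3-(3-methylbut-2-enoyl)-1,3-oxazolidin-2-one | CC(C)=CC(=O)N1[C@@H](Cc2ccccc2)COC1=O | intermediate
11 | 1-bromo-3-methylbut-2-ene | CC(C)=CCBr | starting material
12 | sodium (Z)-dienolate of 10 | [Na+].C=C(C)/C=C(\[O-])N1[C@@H](Cc2ccccc2)COC1=O | intermediate
13 | (4S)-4-benzyl-3-[(2S)-5-methyl-2-(prop-1-en-2-yl)hex-4-enoyl]-1,3-oxazolidin-2-one | C=C(C)[C@H](CC=C(C)C)C(=O)N1[C@@H](Cc2ccccc2)COC1=O | intermediate
14 | (S)-lavandulol, (2S)-5-methyl-2-(prop-1-en-2-yl)hex-4-en-1-ol | OC[C@@H](CC=C(C)C)C(C)=C | intermediate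
15 | (S)-lavandulyl iodide, (3S)-3-(iodomethyl)-2,6-dimethylhepta-1,5-diene | IC[C@@H](CC=C(C)C)C(C)=C | intermediate
16 | dimethyl malonate | COC(=O)CC(=O)OC | starting material
17 | sodium dimethyl malonate | [Na+].COC(=O)[CH-]C(=O)OC | intermediate
18 | dimethyl 2-[(2R)-5-methyl-2-(prop-1-en-2-yl)hex-4-en-1-yl]propanedioate | COC(=O)C(C[C@@H](CC=C(C)C)C(C)=C)C(=O)OC | intermediate
19 | dipotassium 2-[(2R)-5-methyl-2-(prop-1-en-2-yl)hex-4-en-1-yl]propanedioate | [K+].[K+].[O-]C(=O)C(C[C@@H](CC=C(C)C)C(C)=C)C([O-])=O | intermediate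
20 | 2-[(2R)-5-methyl-2-(prop-1-en-2-yl)hex-4-en-1-yl]propanedioic acid | OC(=O)C(C[C@@H](CC=C(C)C)C(C)=C)C(O)=O | intermediate
21 | (4S)-7-methyl-4-(prop-1-en-2-yl)oct-6-enoic acid | OC(=O)CC[C@@H](CC=C(C)C)C(C)=C | intermediate
22 | 1,1-dimethoxyethene | C=C(OC)OC | starting material
23 | (4S)-7-methyl-4-(prop-1-en-2-yl)oct-6-enoyl chloride | ClC(=O)CC[C@@H](CC=C(C)C)C(C)=C | intermediate
24 | (6S)-1,1-dimethoxy-9-methyl-6-(prop-1-en-2-yl)deca-1,8-dien-3-one | COC(OC)=CC(=O)CC[C@@H](CC=C(C)C)C(C)=C | intermediate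
25 | (3Z,6R)-3-(tert-butyldimethylsilyloxy)-1,1-dimethoxy-9-methyl-6-(prop-1-en-2-yl)deca-1,3,8-triene | COC(OC)=C/C(O[Si](C)(C)C(C)(C)C)=C/C[C@@H](CC=C(C)C)C(C)=C | intermediate
26 | (2S)-4a-bromo-7-(tert-butyldimethylsilyloxy)-2-[4-(tert-butyldimethylsilyloxy)phenyl]-5,5-dimethoxy-8-[(2R)-5-methyl-2-(prop-1-en-2-yl)hex-4-en-1-yl]-2,3,4a,5,8,8a-hexahydro-4H-chromen-4-one (mixture at C4a, C8 and C8a) | C=C(C)[C@H](CC=C(C)C)CC1C(O[Si](C)(C)C(C)(C)C)=CC(OC)(OC)C2(Br)C1O[C@H](c1ccc(O[Si](C)(C)C(C)(C)C)cc1)CC2=O | intermediate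
27 | (2S)-7-(tert-butyldimethylsilyloxy)-2-[4-(tert-butyldimethylsilyloxy)phenyl]-5-methoxy-8-[(2R)-5-methyl-2-(prop-1-en-2-yl)hex-4-en-1-yl]-2,3-dihydro-4H-chromen-4-one | C=C(C)[C@H](CC=C(C)C)Cc1c(O[Si](C)(C)C(C)(C)C)cc(OC)c2c1O[C@H](c1ccc(O[Si](C)(C)C(C)(C)C)cc1)CC2=O | intermediate
28 | kushenol U, (2S)-7-hydroxy-2-(4-hydroxyphenyl)-5-methoxy-8-[(2R)-5-methyl-2-(prop-1-en-2-yl)hex-4-en-1-yl]-2,3-dihydro-4H-chromen-4-one | C=C(C)[C@H](CC=C(C)C)Cc1c(O)cc(OC)c2c1O[C@H](c1ccc(O)cc1)CC2=O | target

**Step count**

Total: 12 steps. Longest linear sequence: 10 steps (steps 3 to 12, from auxiliary 7 to 28); the dienophile branch adds steps 1 and 2.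

**Steps most likely to fail**

Step 11 (the labelled step). What may go wrong: the sequence may stop after the first C–C bond because the bromo enol silane does not close onto the ketene acetal cation; the diene may be degraded by the silyl triflate before it is captured; or C2 may lose its configuration by ionisation of the benzylic C2–O1 bond of the O-silylated pyranone. The fallback uses known chemistry, sets out from iodide 15 and comes back at 27: ring A is taken from a ready-made arene and only C2 is set catalytically.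
- Commercial 2′,4′-dihydroxy-6′-methoxyacetophenone is condensed with N,N-dimethylformamide dimethyl acetal to the enaminone (2E)-1-(2,4-dihydroxy-6-methoxyphenyl)-3-(dimethylamino)prop-2-en-1-one F1, which aqueous HCl closes to 7-hydroxy-5-methoxy-4H-chromen-4-one F2.
- N-Iodosuccinimide should iodinate C8 (para to the 5-methoxy group, as in 5,7-dialkoxyflavones) to give 7-hydroxy-8-iodo-5-methoxy-4H-chromen-4-one F3, and TBSCl/imidazole gives 7-(tert-butyldimethylsilyloxy)-8-iodo-5-methoxy-4H-chromen-4-one F4.
- Iodide 15 is converted with Zn dust and LiCl in THF into [(2S)-5-methyl-2-(prop-1-en-2-yl)hex-4-en-1-yl]zinc iodide F5, and Negishi coupling with F4 (Pd(OAc)2, SPhos, THF) gives the chromone 7-(tert-butyldimethylsilyloxy)-5-methoxy-8-[(2R)-5-methyl-2-(prop-1-en-2-yl)hex-4-en-1-yl]-4H-chromen-4-one F6.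
- Rhodium-catalysed asymmetric 1,4-addition (Hayashi–Miyaura reaction) of commercial 4-(tert-butyldimethylsilyloxy)phenylboronic acid to F6 ([Rh(OH)(cod)]2 with an electron-poor chiral BIPHEP-type bisphosphine, ligand antipode chosen for 2S) sets C2 and gives 27, which continues with step 12.

Step 9. What may go wrong: the acylated dimethoxycarbenium chloride may lose chloromethane instead of a proton and so end as the β-keto ester, or enone 24 may be hydrolysed during isolation. The fallback sets out from iodide 15 and comes back at 24, bypassing steps 7 to 9: the C4–C5 bond is made by enolate alkylation instead of the C2–C3 bond by acylation. 4,4-Dimethoxybut-3-en-2-one F7 (from acetyl chloride and two equivalents of 22, the parent case of this acylation) is deprotonated at the methyl group with LiN(iPr)2 in THF at −78 °C to lithium 4,4-dimethoxybuta-1,3-dien-2-olate F8. This kinetic enolate of a vinylogous ester is alkylated with 15 in THF/DMPU (Stork–Danheiser-type α′-alkylation) to give 24.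

Step 1. What may go wrong: the electron-rich aldehyde may react slowly, so that the uncatalysed pathway erodes the enantiomeric purity of 4, or the aryl silyl ether may be lost in the acid stage. The fallback sets out from aldehyde 1 and comes back at 4: the stereocentre is set by hydrogenation and the ring is closed by oxa-Michael addition/elimination.
- Roskamp reaction of 1 with ethyl diazoacetate (SnCl2 cat., CH2Cl2) gives the β-keto ester ethyl 3-[4-(tert-butyldimethylsilyloxy)phenyl]-3-oxopropanoate F9.
- Noyori hydrogenation (RuCl2[(R)-BINAP], H2, EtOH; the antipode that gives the S carbinol with aryl β-keto esters) gives ethyl (3S)-3-[4-(tert-butyldimethylsilyloxy)phenyl]-3-hydroxypropanoate F10.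
- MeNHOMe·HCl/i-PrMgCl converts it into the Weinreb amide (3S)-3-[4-(tert-butyldimethylsilyloxy)phenyl]-3-hydroxy-N-methoxy-N-methylpropanamide F11.
- Excess (Z)-2-ethoxyvinyllithium (from (Z)-1-bromo-2-ethoxyethene and t-BuLi) adds to give the β-ethoxy enone (1Z,5S)-5-[4-(tert-butyldimethylsilyloxy)phenyl]-1-ethoxy-5-hydroxypent-1-en-3-one F12, and catalytic CF3CO2H closes F12 to 4 with loss of ethanol.

**Further compounds**

F1 | step 11 | (2E)-1-(2,4-dihydroxy-6-methoxyphenyl)-3-(dimethylamino)prop-2-en-1-one | CN(C)/C=C/C(=O)c1c(O)cc(O)cc1OC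
F2 | step 11 | 7-hydroxy-5-methoxy-4H-chromen-4-one | COc1cc(O)cc2occc(=O)c12
F3 | step 11 | 7-hydroxy-8-iodo-5-methoxy-4H-chromen-4-one | COc1cc(O)c(I)c2occc(=O)c12
F4 | step 11 | 7-(tert-butyldimethylsilyloxy)-8-iodo-5-methoxy-4H-chromen-4-one | COc1cc(O[Si](C)(C)C(C)(C)C)c(I)c2occc(=O)c12
F5 | step 11 | [(2S)-5-methyl-2-(prop-1-en-2-yl)hex-4-en-1-yl]zinc iodide | I[Zn]C[C@@H](CC=C(C)C)C(C)=C
F6 | step 11 | 7-(tert-butyldimethylsilyloxy)-5-methoxy-8-[(2R)-5-methyl-2-(prop-1-en-2-yl)hex-4-en-1-yl]-4H-chromen-4-one | C=C(C)[C@H](CC=C(C)C)Cc1c(O[Si](C)(C)C(C)(C)C)cc(OC)c2c1occc2=O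
F7 | step 9 | 4,4-dimethoxybut-3-en-2-one | CC(=O)C=C(OC)OC
F8 | step 9 | lithium 4,4-dimethoxybuta-1,3-dien-2-olate | [Li+].C=C([O-])C=C(OC)OC
F9 | step 1 | ethyl 3-[4-(tert-butyldimethylsilyloxy)phenyl]-3-oxopropanoate | CCOC(=O)CC(=O)c1ccc(O[Si](C)(C)C(C)(C)C)cc1
F10 | step 1 | ethyl (3S)-3-[4-(tert-butyldimethylsilyloxy)phenyl]-3-hydroxypropanoate | CCOC(=O)C[C@H](O)c1ccc(O[Si](C)(C)C(C)(C)C)cc1
F11 | step 1 | (3S)-3-[4-(tert-butyldimethylsilyloxy)phenyl]-3-hydroxy-N-methoxy-N-methylpropanamide | CON(C)C(=O)C[C@H](O)c1ccc(O[Si](C)(C)C(C)(C)C)cc1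
F12 | step 1 | (1Z,5S)-5-[4-(tert-butyldimethylsilyloxy)phenyl]-1-ethoxy-5-hydroxypent-1-en-3-one | CCO/C=C\C(=O)C[C@H](O)c1ccc(O[Si](C)(C)C(C)(C)C)cc1
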